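Readings and results stem from a simulated flask for an exercise.

Two runs with the same substrate part on the reagent charge: delta, with 1.2 M of reagent against 0.85 M of substrate, carries product to 100.2%, while beta, with 0.595 M, stands near 69.8% from 5.00 min on.

| setting | beta | delta | flask |
|---|---|---|---|
| substrate | 0.85 M | 0.85 M | 0.85 M |
| reagent | 0.595 M | 1.2 M | 0.595 M |
| initiator | 13 mM | 13 mM | 13 mM |
| remark | the very flask that is asked about, followed so far | run made earlier |  |
| time |  |  | 80 min |

- beta (time / min: substrate / %, product / %): 1.33: 66.9, 33.6; 2.00: 54.3, 45.2; 3.00: 40.2, 60.2; 5.00: 29.2, 70.0; 6.00: 29.4, 69.6; 10.0: 30.1, 70.1; 15.0: 29.8, 69.8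
- delta (time / min: substrate / %, product / %): 5.00: 21.9, 79.2; 6.00: 15.9, 83.5; 10.0: 4.5, 94.1; 15.0: 1.7, 99.7; 25.0: 0, 99.8; 40.0: 0, 100.6; 60.0: 0, 100.2

(scatter of a reading: 0.5 percentage points)

- percentages count the substrate that a species holds: one ended chains A counts as two
- steps thought possible: initiator -> 2 initiating radical; substrate + initiating radical -> capped initiator + first chain carrier; reagent + first chain carrier -> product + second chain carrier; substrate + second chain carrier -> by-product + first chain carrier; 2 first chain carrier -> ended chains A; 2 second chain carrier -> ended chains B
- the reaction counts as stopped when no species that holds the substrate changes by six tenths of a point or more over the second half of the time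

1. the state of affairs at 80 min: stopped, and by what, or still going (the reagent has run out first / it is still moving / all of the substrate has reacted)
2. share of the substrate used up at 80 min
3. product at 80 min, in percent of the substrate charged

Since each product takes one reagent and one substrate, the product ceiling, charged [reagent] over charged [substrate], is 70.0% in beta, which makes reagent the limiting reagent of that flask and leaves 30.0% of the substrate at the plateau. Past the ceiling, first chain carrier meets no further reagent of the 0.595 M charged, so each initiator that falls apart takes two substrates into ended chains A, and the initiator charge is a reserve of 3.06% of the substrate, which places the conversion in beta at 80 min between 70.0% and 73.1%.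

The weak link is the stopping call, since the plateau readings of beta, with their scatter of 0.5 percentage points, show no drift from which to read the initiator's rate. It can be reforged without that rate: a first-order initiator, whatever its rate constant, spends at most a quarter of the reserve between 40.0 min and 80 min, which is 0.76 points, against a mark of 0.6 points, so this reckoning leaves the stopping call open and commits only to the range of the conversion.

The forecast gives it is still moving, 71.7% and 70%, adding: “so the flask is probably still creeping, though this is marginal”.

The state of beta at 80 min is this: the reagent has run out first, with 71.3% of the substrate used up and 70.0% product. The largest change in beta of the share of a substrate, an intermediate or a product over the second half of the time is 0.58 points, against the mark of 0.6 points. The product stands at the ceiling of 70.0%, and the conversion lies 1.3 points beyond it.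

    initiator → 2 initiating radical (k = 1.24 × 10⁻⁴ s⁻¹)
    substrate + initiating radical → capped initiator + first chain carrier (k = 2.44 × 10⁶ M⁻¹ s⁻¹)
    reagent + first chain carrier → product + second chain carrier (k = 2.34 × 10⁵ M⁻¹ s⁻¹)
    substrate + second chain carrier → by-product + first chain carrier (k = 1.27 × 10⁵ M⁻¹ s⁻¹)
    2 first chain carrier → ended chains A (k = 2.70 × 10⁶ M⁻¹ s⁻¹)
    2 second chain carrier → ended chains B (k = 9.90 × 10⁸ M⁻¹ s⁻¹)

A neighbour charged with 1.4 M of substrate has a ceiling of 42.5%; computed, it holds 42.5% product and 56.7% substrate at 80.0 min.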